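The runs were computed from invented constants; scatter was added.

Amounts first: cedar, elm and ash each hold 10 mM of substrate, with partner at 12.0 mM, 27.0 mM and 18.0 mM, and alpha is the run we can read.

| setting | alpha | cedar | elm | ash |
|---|---|---|---|---|
| substrate | 10 mM | 10 mM | 10 mM | 10 mM |
| partner | 12 mM | 12.0 mM | 27.0 mM | 18.0 mM |
| second reagent | 30 mM | 30.0 mM | 30.0 mM | 30.0 mM |
| third reagent | 6 mM | 9.00 mM | 9.00 mM | 9.00 mM |
| remark | run made earlier |  |  |  |
| time |  | 4.0 h | 4.0 h | 4.0 h |

alpha run (percent of the substrate charged)

| time / min | intermediate B / % | intermediate A / % | substrate / % | target / % |
|---|---|---|---|---|
| 6.00 | 0 | 4.8 | 95.6 | 0.3 |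
| 12.0 | 0 | 8.6 | 91.0 | 0.4 |
| 20.0 | 1.2 | 11.0 | 87.2 | 0 |
| 30.0 | 2.9 | 14.4 | 82.8 | 0 |
| 50.0 | 5.7 | 17.4 | 77.9 | 0.6 |
| 80.0 | 10.6 | 17.4 | 71.1 | 0 |

(scatter of a reading: 0.5 percentage points)

- a reading of target is of its free form alone

1. which of these there is most of at the end, counted by the substrate in it, cedar (intermediate A / target / intermediate B / substrate)
2. which of these there is most of at the end, counted by the substrate in it, elm (intermediate A / target / intermediate B / substrate)
3. which of these there is most of at the end, counted by the substrate in it, ash (intermediate A / target / intermediate B / substrate)
4. amount of the one of these that there is most of at the end, in percent of the substrate charged, cedar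
5. amount of the one of these that there is most of at the end, in percent of the substrate charged, elm
6. amount of the one of these that there is most of at the end, in percent of the substrate charged, ash

In the first instants of alpha the substrate loses 0.00786 /min of itself, reckoned over the first 12.0 min. Intermediate A climbs, and intermediate B appears after it. We take this specific rate to follow c(partner).

In the middle, between 50.0 min and 80.0 min, the rate reads 0.00304 /min, which is 38.7% of the early value. Yet the substrate had taken about 2.56 mM of the 12 mM of partner. So we reckon that partner also disappears on its own, in proportion to itself.

Partner then divides between its two ways as c(substrate) against a fixed level, the break-even level 17.9 mM: the c(substrate) at which partner goes equally to the substrate and to its own loss. Summed over a run, partner used equals substrate reacted plus the break-even level times ln(c(substrate) at start / c(substrate) now). Writing this for both alpha windows gave the value, which is a reading and carries their scatter. At the start of cedar the substrate gets 35.8% of the partner used, since the charge lies under the break-even level.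

At the end, the own loss has a half-life of 52.6 min, so over 4.0 h it alone leaves 4.23% of the partner. Partner is therefore the limiting reagent, and substrate stops where the balance closes. That gives 62.8% in cedar, 32.4% in elm and 48.8% in ash.

Cedar keeps more substrate than it reacts. Intermediate A passes on at a read 0.00939 /min, and if we take the reacted substrate as made, on average, at that half-life, we estimate that 82.8% of it has reached intermediate B or gone beyond by 4.0 h. In ash, intermediate B needs 95.3% of the reacted share to pass the substrate, which is more than that estimate, so we put substrate first. In elm, the same estimate puts intermediate B, together with whatever has gone beyond it, near 56.0%, so intermediate B leads there.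

The forecast gives substrate at 51% in cedar, intermediate B at 53% in elm and intermediate B at 43% in ash, on the ground that “The slowing loss and the A plateau suggest reversal”, whereas we reckon with a partner that is lost and put substrate first in ash.

The flasks give substrate at 64.2% in cedar, intermediate B at 40.7% in elm and substrate at 50.4% in ash.

    substrate + partner → intermediate A (k = 0.693 /M/min)
    second reagent + intermediate A → intermediate B (k = 0.324 /M/min)
    partner → decomposed reagent (k = 0.0129 /min)
    target ⇌ isomer of the product (K = 1.10, k = 0.00750 /min)
    third reagent + intermediate B → target (k = 0.231 /M/min)

Ash ends with 12.7 mM of decomposed reagent, and the break-even level times ln(start over end substrate) books 12.3 mM for that loss. For the neighbour flask, elm with 46 mM of partner, the balance gives 12.5% of substrate, and that flask ends at 14.4%.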